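## The problem

Target 27 is the 8-O-(E)-feruloyl ester of an (E,E)-germacra-1(10),4-diene-6,8-diol. Germacrane numbering is used for every intermediate: C1=C10(C14H3)–C9H2–C8H(O-feruloyl)–C7H(iPr)–C6H(OH)–C5H=C4(C15H3)–C3H2–C2H2, ring closed C2–C1.

- A ten-membered carbocycle with two E-trisubstituted olefins has to be made. End-to-end closure of such a ring is slow and strained, and the finished 1,5-diene undergoes Cope rearrangement on heating and transannular cyclisation with acid.
- C6, C7 and C8 (all S) are contiguous. Along the ring path C5→C9 the isopropyl group is trans to O8 but cis to O6, and O6/O8 are 1,3-anti. C7 can send a reagent to the opposite face at C8, but the cis O6 cannot be set by the same logic.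
- Only O8 is acylated, so the two secondary oxygens must be told apart, and 1,3-diol monoesters migrate under base.
- The allylic C6 carbinol, the free phenol and the cinnamate rule out acid, strong base and nucleophiles at the end.
- Feature used by the key step: C10=C1–C2–C3–C4=C5 is a hexa-1,5-diene. Exchanging the C2–C3 bond for a C5–C10 bond gives a cyclohexane C5–C6–C7–C8–C9–C10 that holds all three stereocentres. C10 carries its methyl group exactly where an oxy-Cope rearrangement leaves an enolate oxygen.
- Second feature: a free O6–H beside an O8-acyl group in 1,3-anti relation is what hydride transfer from an O8 hemiacetal to a C6 ketone delivers. C6 therefore needs no control before the last steps.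

## Retrosynthesis

**27 ⇒ 26 ⇒ 23 + 25.** After unmasking the phenol (26), the O8–acyl bond and the C6–H bond are cut together (Evans–Tishchenko retron). The neighbouring cuts are acylation of a 6,8-diol, which needs O6/O8 differentiation and a correct C6 beforehand, and esterification followed by external reduction, which has no internal control. This cut puts the ester on O8 only and sets C6 from C8 in one operation. Hydroxy enone 23 has one stereocentre fewer and no protecting groups; aldehyde 25 is silylated coniferaldehyde 24. The forward reaction must pass the hemiacetal hydride to C6 inside the ten-membered ring.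

**23 ⇒ 22 ⇒ 21.** The C6 carbonyl comes from chemoselective oxidation of the allylic alcohol of diol 22, itself from bis-silyl ether 21. Because C6 becomes sp2 here, every earlier intermediate may carry O6 in whatever configuration is easiest to make. This removes the cis-O6 problem from the ring construction.

**21 ⇒ 19 + 20.** The C10–C14 bond is cut: the methyl group comes from MeMgBr (20) and enol triflate 19. This lets C10 carry oxygen in the precursor; the coupling must retain the double-bond geometry.

**19 ⇒ 17 (key).** The C2–C3 bond is cut and the C5–C10 bond restored: an anionic oxy-Cope retron with the enolate trapped as triflate. Against cutting C5–C6 or C6–C7 (macrocyclisations), this cut forms the ring by enlargement and fixes both olefin geometries through one chair. Precursor 17 is a cyclohexanol in which all substituents are equatorial except the hydroxyl. The forward step needs the two alkenyl groups trans.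

**17 ⇒ 15 + 16.** The C10–C1 bond is cut: vinyl addition to cyclohexanone 15 trans to the C5 isopropenyl group.

**15 ⇒ 14 ⇒ 12 ⇒ 10 ⇒ 9 ⇒ 7.** The C8–O and C6–O bonds are cut. Each oxygen enters by conjugate borylation/oxidation anti to the C7 isopropyl group. The enone is moved from C5=C6 to C8=C9 by Saegusa–Ito oxidation (12 from 10). The result is the all-equatorial, thermodynamically favoured ketone; only the C7/C8 trans relation is carried to the target.

**7 ⇒ 5 + 6; 5 ⇒ 4 ⇒ 1 + 2.** The C5–C4 bond is cut (Suzuki coupling of iodoenone 5 with isopropenylboronate 6). Enone 4, (S)-cryptone, comes from 3-methylbutanal 1 and but-3-en-2-one 2 by organocatalytic Michael addition and aldol condensation, which sets C7, the only stereocentre that needs a chiral catalyst.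

## Roads not taken

**Alternative 1:** the most obvious plan. Cut C5–C6 and close the ring by Nozaki–Hiyama–Kishi reaction (CrCl2/NiCl2) of open-chain iodo-aldehyde A1 to macrocyclic allylic alcohol A2.
- A1 needs both E-trisubstituted olefins and the C7/C8 pair built separately on a chain.
- The closure is an end-to-end cyclisation to a strained E,E-cyclodecadiene at high dilution.
- C6 would rest on the Felkin-versus-chelate preference of an α-branched β-alkoxy aldehyde inside a macrocyclic transition state.
- O6/O8 differentiation is still needed (hence the extra protecting group in A1).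
- The chosen plan forms the ring by concerted enlargement, sets both geometries in one chair and sets C6 by internal hydride delivery.

**Alternative 2:** cut C6–C7. Intramolecular carbonyl allylation (Pd(PPh3)4/Et2Zn umpolung, or CrCl2) of chloro-aldehyde A3, a farnesal-type chain oxygenated at C8, closes the ring through the γ-carbon to isopropenyl carbinol A4.
- C6 and C7 are both created in the ring closure, governed by allyl geometry in a ten-membered closed transition state and only remotely by C8.
- The isopropenyl group must then be hydrogenated selectively next to two ring olefins and an allylic alcohol.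
- The diol must again be differentiated.
- In the chosen plan C7 is set first and controls C8 on a rigid six-membered ring.

**Alternative 3:** the other [3,3] mapping, with the carbinol at C6 (break C1–C6, form C8–C9). Dialkenyl carbinol A5, from isopiperitenone, would give C6 ketone A6 directly by anionic oxy-Cope rearrangement.
- C4=C5 lies inside the six-membered ring of A5 and is therefore delivered Z.
- C7 would be set by unselective enolate protonation.
- C8 stays unoxygenated unless a β-oxygenated alkenyl metal, prone to β-elimination, is used.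
- The chosen mapping keeps both olefins outside the cyclohexane, so both emerge E, and keeps C7 and C8 as ring stereocentres.

Key step: step 10

Assumption: the (S)-configured diphenylprolinol methyl ether is taken to give the 2S Michael adduct 3 (enone on the enamine face away from the diarylmethyl arm); if the sense were opposite, the enantiomeric catalyst would be used.

## Route

Step 1
Reactants: 1 3-methylbutanal; 2 but-3-en-2-one
Product: 4 (4S)-4-(propan-2-yl)cyclohex-2-en-1-one, via (2S)-5-oxo-2-(propan-2-yl)hexanal 3 (not isolated)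
Conditions: (S)-2-[methoxy(diphenyl)methyl]pyrrolidine (5 mol%), ethyl 3,4-dihydroxybenzoate (20 mol%), neat, 4 °C; then LiOH, iPrOH, rt
Reagents that add atoms: none
Why: Enamine-catalysed Michael addition to the vinyl ketone sets C7, and the crude keto-aldehyde closes by intramolecular aldol condensation (Robinson-type annulation) under hydroxide mild enough to leave the γ-stereocentre intact.

Step 2
Reactants: 4 (4S)-4-(propan-2-yl)cyclohex-2-en-1-one
Product: 5 (4S)-2-iodo-4-(propan-2-yl)cyclohex-2-en-1-one
Conditions: I2, pyridine, CH2Cl2, 0 °C to rt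
Reagents that add atoms: iodine, [I][I]
Why: α-Iodination of a cyclic enone by conjugate addition of pyridine, iodination of the enolate and elimination; C7 is not involved.

Step 3
Reactants: 5 (4S)-2-iodo-4-(propan-2-yl)cyclohex-2-en-1-one; 6 4,4,5,5-tetramethyl-2-(prop-1-en-2-yl)-1,3,2-dioxaborolane
Product: 7 (4S)-4-(propan-2-yl)-2-(prop-1-en-2-yl)cyclohex-2-en-1-one
Conditions: PdCl2(dppf) (3 mol%), K3PO4, THF/H2O, 40 °C; product used without storage
Reagents that add atoms: none
Why: Suzuki–Miyaura coupling of a 2-iodoenone with an alkenyl pinacolboronate places the C4/C3/C15 isopropenyl unit on C5 before any base-labile β-oxygen is present.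

Step 4
Reactants: 7 (4S)-4-(propan-2-yl)-2-(prop-1-en-2-yl)cyclohex-2-en-1-one
Product: 9 (2R,3S,4S)-3-hydroxy-4-(propan-2-yl)-2-(prop-1-en-2-yl)cyclohexan-1-one, via C6 pinacolboronate 8 (not isolated)
Conditions: CuCl (5 mol%), DPEphos (5 mol%), NaOtBu (6 mol%), B2pin2, MeOH (2 equiv), THF, 0 °C to rt; then NaBO3·4H2O, THF/H2O, rt
Reagents that add atoms: bis(pinacolato)diboron, CC1(C)OB(B2OC(C)(C)C(C)(C)O2)OC1(C)C (boron kept only in 8); sodium perborate, [Na+].[O-]OB=O (gives the hydroxyl oxygen)
Why: Copper-catalysed conjugate borylation followed by stereoretentive C–B oxidation; the Cu–Bpin species adds to C6 opposite the neighbouring C7 isopropyl group (as organocopper additions to 4-substituted cyclohexenones do), α-protonation of the dienolate keeps the isopropenyl double bond out of conjugation, and C5 should settle as the equatorial epimer (its configuration is erased in step 10).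

Step 5
Reactants: 9 (2R,3S,4S)-3-hydroxy-4-(propan-2-yl)-2-(prop-1-en-2-yl)cyclohexan-1-one
Product: 10 (2R,3S,4S)-3-[(tert-butyldimethylsilyl)oxy]-4-(propan-2-yl)-2-(prop-1-en-2-yl)cyclohexan-1-one
Conditions: TBSOTf, 2,6-lutidine, CH2Cl2, −78 to 0 °C
Reagents that add atoms: tert-butyldimethylsilyl trifluoromethanesulfonate, CC(C)(C)[Si](C)(C)OS(=O)(=O)C(F)(F)F
Why: Silylation of a hindered secondary alcohol with a silyl triflate and a non-nucleophilic base at low temperature, which should leave the β-hydroxy ketone free of retro-aldol cleavage and elimination.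

Step 6
Reactants: 10 (2R,3S,4S)-3-[(tert-butyldimethylsilyl)oxy]-4-(propan-2-yl)-2-(prop-1-en-2-yl)cyclohexan-1-one
Product: 12 (4R,5S,6R)-5-[(tert-butyldimethylsilyl)oxy]-4-(propan-2-yl)-6-(prop-1-en-2-yl)cyclohex-2-en-1-one, via trimethylsilyl enol ether 11 (not isolated)
Conditions: LiN(iPr)2, THF, −78 °C, then Me3SiCl; then Pd(OAc)2 (1.1 equiv), MeCN, rt
Reagents that add atoms: chlorotrimethylsilane, C[Si](C)(C)Cl (silicon kept only in 11)
Why: Kinetic deprotonation by the hindered amide at the open C9 methylene (C5 is a shielded methine) gives the C9=C10 silyl enol ether, and Saegusa–Ito oxidation turns it into the C8=C9 enone under neutral conditions.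

Step 7
Reactants: 12 (4R,5S,6R)-5-[(tert-butyldimethylsilyl)oxy]-4-(propan-2-yl)-6-(prop-1-en-2-yl)cyclohex-2-en-1-one
Product: 14 (2R,3S,4R,5S)-3-[(tert-butyldimethylsilyl)oxy]-5-hydroxy-4-(propan-2-yl)-2-(prop-1-en-2-yl)cyclohexan-1-one, via C8 pinacolboronate 13 (not isolated)
Conditions: CuCl (5 mol%), DPEphos (5 mol%), NaOtBu (6 mol%), B2pin2, MeOH (2 equiv), THF, 0 °C to rt; then NaBO3·4H2O, THF/H2O, rt
Reagents that add atoms: bis(pinacolato)diboron, CC1(C)OB(B2OC(C)(C)C(C)(C)O2)OC1(C)C (boron kept only in 13); sodium perborate, [Na+].[O-]OB=O (gives the hydroxyl oxygen)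
Why: Second copper-catalysed conjugate borylation/oxidation; addition to C8 again occurs anti to the C7 isopropyl group, which sets the C7/C8 trans relation of the target, and the nearly base-free medium spares the β-silyloxy group.

Step 8
Reactants: 14 (2R,3S,4R,5S)-3-[(tert-butyldimethylsilyl)oxy]-5-hydroxy-4-(propan-2-yl)-2-(prop-1-en-2-yl)cyclohexan-1-one
Product: 15 (2R,3S,4R,5S)-3,5-bis[(tert-butyldimethylsilyl)oxy]-4-(propan-2-yl)-2-(prop-1-en-2-yl)cyclohexan-1-one
Conditions: TBSOTf, 2,6-lutidine, CH2Cl2, −78 to 0 °C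
Reagents that add atoms: tert-butyldimethylsilyl trifluoromethanesulfonate, CC(C)(C)[Si](C)(C)OS(=O)(=O)C(F)(F)F
Why: Same low-temperature silylation as in step 5; the product is a chair ketone with all four substituents equatorial.

Step 9
Reactants: 15 (2R,3S,4R,5S)-3,5-bis[(tert-butyldimethylsilyl)oxy]-4-(propan-2-yl)-2-(prop-1-en-2-yl)cyclohexan-1-one; 16 ethenylmagnesium bromide
Product: 17 (1R,2R,3S,4R,5S)-3,5-bis[(tert-butyldimethylsilyl)oxy]-1-ethenyl-4-(propan-2-yl)-2-(prop-1-en-2-yl)cyclohexan-1-ol
Conditions: CH2=CHMgBr, CeCl3 (anhydrous), THF, −78 °C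
Reagents that add atoms: none
Why: 1,2-Addition of the CeCl3-modified Grignard reagent, whose low basicity avoids enolisation and loss of the β-silyloxy groups; attack from the equatorial direction, trans to the equatorial C5 isopropenyl group, gives the axial alcohol with the two alkenyl groups trans-diequatorial.

Step 10
Reactants: 17 (1R,2R,3S,4R,5S)-3,5-bis[(tert-butyldimethylsilyl)oxy]-1-ethenyl-4-(propan-2-yl)-2-(prop-1-en-2-yl)cyclohexan-1-ol
Product: 19 (1Z,5E,7R,8R,9S)-7,9-bis[(tert-butyldimethylsilyl)oxy]-5-methyl-8-(propan-2-yl)cyclodeca-1,5-dien-1-yl trifluoromethanesulfonate, via potassium enolate 18 (not isolated)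
Conditions: KN(SiMe3)2, 18-crown-6, THF, −78 to 0 °C; then PhNTf2, −78 °C to rt
Reagents that add atoms: N-phenylbis(trifluoromethanesulfonimide), O=S(=O)(N(c1ccccc1)S(=O)(=O)C(F)(F)F)C(F)(F)F
Why: Deprotonation gives the potassium alkoxide, held as a loose ion pair by the crown ether, which undergoes an anionic oxy-Cope [3,3]-sigmatropic shift in which C2–C3 forms as C5–C10 breaks, and the resulting enolate 18 is O-sulfonylated in the same flask. The closest known reaction type is the ring expansion of trans-1,2-dialkenylcyclohexanols to (E)-cyclodec-5-enones with trapping of the regiodefined enolate. The ten-membered ring is not closed end to end: it arises by concerted four-carbon enlargement of the cyclohexane through a chair transition state fused trans to the six-membered ring, so no dilution is needed. No stereocentre is created; C5 and C10 are erased and the two stereogenic double bonds are set instead. C6 sits pseudo-equatorial on the chair and so ends trans to C3 across C4=C5 (E), and C9 sits pseudo-equatorial so that the enolate oxygen is cis to C2 (Z triflate), the geometry that becomes 1(10)E on methylation. The step needs chair over boat, [3,3] over [1,3]-shift or fragmentation, and O- over C-sulfonylation; the trans-diequatorial alkenyl groups on an all-equatorial chair and the crown-separated potassium enolate with a hard sulfonyl donor should secure these. The equatorial silyl ethers lie too far from the axial alkoxide to migrate, and the enolate, formed away from C9 without any proton source, cannot expel the C8 silyloxy group.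

Step 11
Reactants: 19 (1Z,5E,7R,8R,9S)-7,9-bis[(tert-butyldimethylsilyl)oxy]-5-methyl-8-(propan-2-yl)cyclodeca-1,5-dien-1-yl trifluoromethanesulfonate; 20 methylmagnesium bromide
Product: 21 (1E,5E,7R,8R,9S)-7,9-bis[(tert-butyldimethylsilyl)oxy]-1,5-dimethyl-8-(propan-2-yl)cyclodeca-1,5-diene
Conditions: MeMgBr, Fe(acac)3 (5 mol%), THF/NMP, −30 to 0 °C
Reagents that add atoms: none
Why: Iron-catalysed cross-coupling of an alkenyl triflate with a methyl Grignard reagent proceeds with retention of double-bond geometry, so the Z triflate gives the 1(10)E olefin carrying C14; silyl ethers and the trisubstituted olefin are inert.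

Step 12
Reactants: 21 (1E,5E,7R,8R,9S)-7,9-bis[(tert-butyldimethylsilyl)oxy]-1,5-dimethyl-8-(propan-2-yl)cyclodeca-1,5-diene
Product: 22 (1S,2R,3R,4E,8E)-5,9-dimethyl-2-(propan-2-yl)cyclodeca-4,8-diene-1,3-diol
Conditions: Bu4NF, THF, rt to 40 °C
Reagents that add atoms: none
Why: Fluoride cleavage of both silyl ethers under non-acidic conditions, which avoids transannular cyclisation of the 1,5-diene.

Step 13
Reactants: 22 (1S,2R,3R,4E,8E)-5,9-dimethyl-2-(propan-2-yl)cyclodeca-4,8-diene-1,3-diol
Product: 23 (2E,6E,9S,10R)-9-hydroxy-3,7-dimethyl-10-(propan-2-yl)cyclodeca-2,6-dien-1-one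
Conditions: MnO2 (activated, excess), CH2Cl2, rt
Reagents that add atoms: none
Why: MnO2 oxidises only the allylic C6 carbinol and leaves the homoallylic C8 hydroxyl, so the two oxygens are told apart without protecting groups and the provisional C6 centre is erased.

Step 14
Reactants: 24 (2E)-3-(4-hydroxy-3-methoxyphenyl)prop-2-enal
Product: 25 (2E)-3-{4-[(tert-butyldimethylsilyl)oxy]-3-methoxyphenyl}prop-2-enal
Conditions: TBSCl, imidazole, DMF, rt
Reagents that add atoms: tert-butyldimethylsilyl chloride, CC(C)(C)[Si](C)(C)Cl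
Why: Standard silylation of a phenol; it removes the acidic proton that would quench the samarium alkoxide catalyst of step 15.

Step 15
Reactants: 23 (2E,6E,9S,10R)-9-hydroxy-3,7-dimethyl-10-(propan-2-yl)cyclodeca-2,6-dien-1-one; 25 (2E)-3-{4-[(tert-butyldimethylsilyl)oxy]-3-methoxyphenyl}prop-2-enal
Product: 26 (1S,2S,3S,4E,8E)-3-hydroxy-5,9-dimethyl-2-(propan-2-yl)cyclodeca-4,8-dien-1-yl (2E)-3-{4-[(tert-butyldimethylsilyl)oxy]-3-methoxyphenyl}prop-2-enoate
Conditions: SmI2 (30 mol%) pre-mixed with 25 (4 equiv), THF, −10 °C, then 23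
Reagents that add atoms: none
Why: Evans–Tishchenko reaction: the C8 hydroxyl forms a samarium-bound hemiacetal with 25 and its hydride passes to the C6 carbonyl through a six-membered chair transition state, giving the 1,3-anti diol (C6 S) with the oxidised aldehyde left as the cinnamate on O8 only; SmI2 is first converted by the aldehyde into the trivalent samarium alkoxide, so the enone never meets the reductant.

Step 16
Reactants: 26 (1S,2S,3S,4E,8E)-3-hydroxy-5,9-dimethyl-2-(propan-2-yl)cyclodeca-4,8-dien-1-yl (2E)-3-{4-[(tert-butyldimethylsilyl)oxy]-3-methoxyphenyl}prop-2-enoate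
Product: 27 (1S,2S,3S,4E,8E)-3-hydroxy-5,9-dimethyl-2-(propan-2-yl)cyclodeca-4,8-dien-1-yl (2E)-3-(4-hydroxy-3-methoxyphenyl)prop-2-enoate
Conditions: Bu4NF/AcOH (1:1), THF, 0 °C
Reagents that add atoms: none
Why: Buffered fluoride cleaves the aryl silyl ether much faster than it touches the alcohol or the ester, and the acetic acid buffer suppresses alkoxide-mediated 1,3-acyl migration.

## Compound list

1 | 3-methylbutanal | CC(C)CC=O | starting material
2 | but-3-en-2-one | CC(=O)C=C | starting material
3 | (2S)-5-oxo-2-(propan-2-yl)hexanal | O=C[C@H](C(C)C)CCC(C)=O | intermediate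
4 | (4S)-4-(propan-2-yl)cyclohex-2-en-1-one | O=C1C=C[C@H](C(C)C)CC1 | intermediate
5 | (4S)-2-iodo-4-(propan-2-yl)cyclohex-2-en-1-one | O=C1C(I)=C[C@H](C(C)C)CC1 | intermediate
6 | 4,4,5,5-tetramethyl-2-(prop-1-en-2-yl)-1,3,2-dioxaborolane | CC(=C)B1OC(C)(C)C(C)(C)O1 | starting material
7 | (4S)-4-(propan-2-yl)-2-(prop-1-en-2-yl)cyclohex-2-en-1-one | O=C1C(C(C)=C)=C[C@H](C(C)C)CC1 | intermediate
8 | (2S,3S,4R)-4-(propan-2-yl)-2-(prop-1-en-2-yl)-3-(4,4,5,5-tetramethyl-1,3,2-dioxaborolan-2-yl)cyclohexan-1-one | O=C1CC[C@@H](C(C)C)[C@H](B2OC(C)(C)C(C)(C)O2)[C@H]1C(C)=C | intermediate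
9 | (2R,3S,4S)-3-hydroxy-4-(propan-2-yl)-2-(prop-1-en-2-yl)cyclohexan-1-one | O=C1CC[C@@H](C(C)C)[C@H](O)[C@H]1C(C)=C | intermediate
10 | (2R,3S,4S)-3-[(tert-butyldimethylsilyl)oxy]-4-(propan-2-yl)-2-(prop-1-en-2-yl)cyclohexan-1-one | O=C1CC[C@@H](C(C)C)[C@H](O[Si](C)(C)C(C)(C)C)[C@H]1C(C)=C | intermediate
11 | (4S,5S,6R)-5-[(tert-butyldimethylsilyl)oxy]-4-(propan-2-yl)-6-(prop-1-en-2-yl)-1-[(trimethylsilyl)oxy]cyclohex-1-ene | C[Si](C)(C)OC1=CC[C@@H](C(C)C)[C@H](O[Si](C)(C)C(C)(C)C)[C@H]1C(C)=C | intermediate
12 | (4R,5S,6R)-5-[(tert-butyldimethylsilyl)oxy]-4-(propan-2-yl)-6-(prop-1-en-2-yl)cyclohex-2-en-1-one | O=C1C=C[C@@H](C(C)C)[C@H](O[Si](C)(C)C(C)(C)C)[C@H]1C(C)=C | intermediate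
13 | (2R,3S,4S,5S)-3-[(tert-butyldimethylsilyl)oxy]-4-(propan-2-yl)-2-(prop-1-en-2-yl)-5-(4,4,5,5-tetramethyl-1,3,2-dioxaborolan-2-yl)cyclohexan-1-one | O=C1C[C@H](B2OC(C)(C)C(C)(C)O2)[C@@H](C(C)C)[C@H](O[Si](C)(C)C(C)(C)C)[C@H]1C(C)=C | intermediate
14 | (2R,3S,4R,5S)-3-[(tert-butyldimethylsilyl)oxy]-5-hydroxy-4-(propan-2-yl)-2-(prop-1-en-2-yl)cyclohexan-1-one | O=C1C[C@H](O)[C@@H](C(C)C)[C@H](O[Si](C)(C)C(C)(C)C)[C@H]1C(C)=C | intermediate
15 | (2R,3S,4R,5S)-3,5-bis[(tert-butyldimethylsilyl)oxy]-4-(propan-2-yl)-2-(prop-1-en-2-yl)cyclohexan-1-one | O=C1C[C@H](O[Si](C)(C)C(C)(C)C)[C@@H](C(C)C)[C@H](O[Si](C)(C)C(C)(C)C)[C@H]1C(C)=C | intermediate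
16 | ethenylmagnesium bromide | C=C[Mg]Br | starting material
17 | (1R,2R,3S,4R,5S)-3,5-bis[(tert-butyldimethylsilyl)oxy]-1-ethenyl-4-(propan-2-yl)-2-(prop-1-en-2-yl)cyclohexan-1-ol | C=C[C@]1(O)C[C@H](O[Si](C)(C)C(C)(C)C)[C@@H](C(C)C)[C@H](O[Si](C)(C)C(C)(C)C)[C@H]1C(C)=C | intermediate
18 | potassium (1Z,5E,7R,8R,9S)-7,9-bis[(tert-butyldimethylsilyl)oxy]-5-methyl-8-(propan-2-yl)cyclodeca-1,5-dien-1-olate | [K+].[O-]/C1=C\CC/C(C)=C/[C@@H](O[Si](C)(C)C(C)(C)C)[C@H](C(C)C)[C@@H](O[Si](C)(C)C(C)(C)C)C1 | intermediate
19 | (1Z,5E,7R,8R,9S)-7,9-bis[(tert-butyldimethylsilyl)oxy]-5-methyl-8-(propan-2-yl)cyclodeca-1,5-dien-1-yl trifluoromethanesulfonate | O=S(=O)(O/C1=C\CC/C(C)=C/[C@@H](O[Si](C)(C)C(C)(C)C)[C@H](C(C)C)[C@@H](O[Si](C)(C)C(C)(C)C)C1)C(F)(F)F | intermediate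
20 | methylmagnesium bromide | C[Mg]Br | starting material
21 | (1E,5E,7R,8R,9S)-7,9-bis[(tert-butyldimethylsilyl)oxy]-1,5-dimethyl-8-(propan-2-yl)cyclodeca-1,5-diene | C/C1=C\CC/C(C)=C/[C@@H](O[Si](C)(C)C(C)(C)C)[C@H](C(C)C)[C@@H](O[Si](C)(C)C(C)(C)C)C1 | intermediate
22 | (1S,2R,3R,4E,8E)-5,9-dimethyl-2-(propan-2-yl)cyclodeca-4,8-diene-1,3-diol | C/C1=C\CC/C(C)=C/[C@@H](O)[C@H](C(C)C)[C@@H](O)C1 | intermediate
23 | (2E,6E,9S,10R)-9-hydroxy-3,7-dimethyl-10-(propan-2-yl)cyclodeca-2,6-dien-1-one | C/C1=C\CC/C(C)=C/C(=O)[C@H](C(C)C)[C@@H](O)C1 | intermediate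
24 | (2E)-3-(4-hydroxy-3-methoxyphenyl)prop-2-enal | COc1cc(/C=C/C=O)ccc1O | starting material
25 | (2E)-3-{4-[(tert-butyldimethylsilyl)oxy]-3-methoxyphenyl}prop-2-enal | COc1cc(/C=C/C=O)ccc1O[Si](C)(C)C(C)(C)C | intermediate
26 | (1S,2S,3S,4E,8E)-3-hydroxy-5,9-dimethyl-2-(propan-2-yl)cyclodeca-4,8-dien-1-yl (2E)-3-{4-[(tert-butyldimethylsilyl)oxy]-3-methoxyphenyl}prop-2-enoate | COc1cc(/C=C/C(=O)O[C@H]2C/C(C)=C/CC/C(C)=C/[C@H](O)[C@@H]2C(C)C)ccc1O[Si](C)(C)C(C)(C)C | intermediate
27 | (1S,2S,3S,4E,8E)-3-hydroxy-5,9-dimethyl-2-(propan-2-yl)cyclodeca-4,8-dien-1-yl (2E)-3-(4-hydroxy-3-methoxyphenyl)prop-2-enoate | COc1cc(/C=C/C(=O)O[C@H]2C/C(C)=C/CC/C(C)=C/[C@H](O)[C@@H]2C(C)C)ccc1O | target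

## Step count and least certain steps

Total: 16 steps (15 in the main line, 1 for aldehyde 25). Longest linear sequence: 15 steps (steps 1–13, 15 and 16).

**Step 10 (key step).** Most likely failure: heterolysis of the C5–C10 bond of the alkoxide (fragmentation or [1,3]-shift) in place of the concerted chair process, or base-induced loss of a β-silyloxy group, or partial C-sulfonylation of the enolate. Fallback, from 17: treatment with PdCl2(PhCN)2 (divalent palladium, catalytic) in THF at rt should bring about the cyclisation-induced oxy-Cope rearrangement under neutral conditions, the 1,1-disubstituted isopropenyl group stabilising the developing positive charge at C4. This gives the cyclodecenone F1. Kinetic enolisation of F1 with KN(SiMe3)2 at the C1 methylene (the C9 methylene is deactivated by the adjacent silyloxy-bearing carbon), followed by PhNTf2, returns to the route at 19.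

**Step 15.** Most likely failure: poor reach of the hemiacetal hydride to C6 within the ten-membered ring (slow transfer or delivery through a non-chair geometry with loss of anti selectivity), retro-aldol opening of the strained hydroxy enone on the Lewis-acidic samarium centre, or 1,3-acyl migration after transfer. Fallback, from 25 and 23: Pinnick oxidation of 25 (NaClO2, NaH2PO4, 2-methylbut-2-ene) gives the silyl-protected ferulic acid F2. Steglich esterification of 23 with F2 at 0 °C gives the keto ester F3, in which the regiochemistry is unambiguous because 23 has a single hydroxyl. Reagent-controlled Corey–Bakshi–Shibata reduction of the enone carbonyl ((S)-2-methyl-CBS-oxazaborolidine, catecholborane, the alkenyl arm acting as the large group) returns to the route at 26.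

**Step 9.** Most likely failure: poor facial selectivity, axial attack giving the cis-dialkenyl carbinol, which would rearrange through a transition state that delivers a Z olefin. Fallback, from 15: Corey–Chaykovsky reaction with dimethylsulfoxonium methylide, which adds reversibly and places the new C–C bond equatorial, gives the spiro-epoxide F4. Opening of F4 with excess dimethylsulfonium methylide (one-carbon homologation of an epoxide to an allylic alcohol) returns to the route at 17.

**Step 4.** Most likely failure: slow conjugate borylation at the hindered trisubstituted enone, or base-induced migration of the isopropenyl double bond into conjugation with the ketone. Fallback, from 7: nucleophilic epoxidation (H2O2, NaOH, MeOH, 0 °C), anti to the isopropyl group, gives the epoxy ketone F5. Reductive cleavage of the Cα–O bond of F5 with SmI2 (THF/MeOH, −78 °C) returns to the route at 9.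

## Further compounds

F1 | step 10 | (5E,7R,8R,9S)-7,9-bis[(tert-butyldimethylsilyl)oxy]-5-methyl-8-(propan-2-yl)cyclodec-5-en-1-one | O=C1CCC/C(C)=C/[C@@H](O[Si](C)(C)C(C)(C)C)[C@H](C(C)C)[C@@H](O[Si](C)(C)C(C)(C)C)C1
F2 | step 15 | (2E)-3-{4-[(tert-butyldimethylsilyl)oxy]-3-methoxyphenyl}prop-2-enoic acid | COc1cc(/C=C/C(=O)O)ccc1O[Si](C)(C)C(C)(C)C
F3 | step 15 | (1S,2R,4E,8E)-5,9-dimethyl-3-oxo-2-(propan-2-yl)cyclodeca-4,8-dien-1-yl (2E)-3-{4-[(tert-butyldimethylsilyl)oxy]-3-methoxyphenyl}prop-2-enoate | COc1cc(/C=C/C(=O)O[C@H]2C/C(C)=C/CC/C(C)=C/C(=O)[C@@H]2C(C)C)ccc1O[Si](C)(C)C(C)(C)C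
F4 | step 9 | (3S,4R,5S,6R,7S)-5,7-bis[(tert-butyldimethylsilyl)oxy]-6-(propan-2-yl)-4-(prop-1-en-2-yl)-1-oxaspiro[2.5]octane | C1O[C@]12C[C@H](O[Si](C)(C)C(C)(C)C)[C@@H](C(C)C)[C@H](O[Si](C)(C)C(C)(C)C)[C@H]2C(C)=C
F5 | step 4 | (1S,5S,6S)-5-(propan-2-yl)-1-(prop-1-en-2-yl)-7-oxabicyclo[4.1.0]heptan-2-one | O=C1CC[C@@H](C(C)C)[C@@H]2O[C@]12C(C)=C
A1 | alternative 1 | (2R,3S,5E,9E)-10-iodo-3-[(4-methoxyphenyl)methoxy]-5,9-dimethyl-2-(propan-2-yl)deca-5,9-dienal | O=C[C@H](C(C)C)[C@@H](OCc1ccc(OC)cc1)C/C(C)=C/CC/C(C)=C/I
A2 | alternative 1 | (1S,2E,6E,9S,10S)-9-[(4-methoxyphenyl)methoxy]-3,7-dimethyl-10-(propan-2-yl)cyclodeca-2,6-dien-1-ol | C/C1=C\CC/C(C)=C/[C@H](O)[C@H](C(C)C)[C@@H](OCc2ccc(OC)cc2)C1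
A3 | alternative 2 | (2E,6E,9S,10E)-9-[(tert-butyldimethylsilyl)oxy]-12-chloro-3,7,11-trimethyldodeca-2,6,10-trienal | O=C/C=C(C)/CC/C=C(C)/C[C@H](O[Si](C)(C)C(C)(C)C)/C=C(C)/CCl
A4 | alternative 2 | (1S,2E,6E,9S,10S)-9-[(tert-butyldimethylsilyl)oxy]-3,7-dimethyl-10-(prop-1-en-2-yl)cyclodeca-2,6-dien-1-ol | C/C1=C\CC/C(C)=C/[C@H](O)[C@H](C(C)=C)[C@@H](O[Si](C)(C)C(C)(C)C)C1
A5 | alternative 3 | (1S,6S)-3-methyl-1-(3-methylbut-1-en-2-yl)-6-(prop-1-en-2-yl)cyclohex-2-en-1-ol | CC1=C[C@@](O)(C(=C)C(C)C)[C@H](C(C)=C)CC1
A6 | alternative 3 | (2Z,6E)-3,7-dimethyl-10-(propan-2-yl)cyclodeca-2,6-dien-1-one (C10 configuration not controlled) | O=C1/C=C(C)\CC/C=C(C)/CCC1C(C)C
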